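How much of the winter charge has turned by the asked time, given that the winter flask has the dusk charge and the dusk run has a reading at that very time?

| setting | spring | noon | dusk | midnight | winter |
|---|---|---|---|---|---|
| substrate | 0.800 M | 0.800 M | 2.40 M | 0.800 M | 2.40 M |
| free catalyst | 0.0240 M | 0.0720 M | 0.0240 M | 0.0240 M | 0.0240 M |
| product |  |  |  | 0.400 M |  |
| time |  |  |  |  | 5.0 h |

| run | time / h | [product] / M |
|---|---|---|
| spring run | 0.18 | 0.0229 |
| spring run | 0.54 | 0.0701 |
| spring run | 1.0 | 0.1241 |
| spring run | 1.6 | 0.1883 |
| spring run | 2.4 | 0.2672 |
| spring run | 3.2 | 0.3272 |
| spring run | 4.0 | 0.3863 |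
| spring run | 5.0 | 0.4456 |
| noon run | 0.18 | 0.0609 |
| noon run | 0.54 | 0.1903 |
| noon run | 1.0 | 0.3239 |
| noon run | 1.6 | 0.4599 |
| noon run | 2.4 | 0.5832 |
| noon run | 3.2 | 0.6605 |
| noon run | 4.0 | 0.7168 |
| noon run | 5.0 | 0.7497 |
| dusk run | 0.18 | 0.0427 |
| dusk run | 0.54 | 0.1341 |
| dusk run | 1.0 | 0.2495 |
| dusk run | 1.6 | 0.3921 |
| dusk run | 2.4 | 0.5633 |
| dusk run | 3.2 | 0.7209 |
| dusk run | 4.0 | 0.8630 |
| dusk run | 5.0 | 1.0421 |
| midnight run | 0.18 | 0.4233 |
| midnight run | 0.54 | 0.4796 |
| midnight run | 1.0 | 0.5486 |
| midnight run | 1.6 | 0.6218 |
| midnight run | 2.4 | 0.7069 |
| midnight run | 3.2 | 0.7807 |
| midnight run | 4.0 | 0.8395 |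
| midnight run | 5.0 | 0.9049 |

(scatter of a reading: 0.002 M)

* how the opening rate goes with [free catalyst] round the charge of the spring run: the exponent of the rate at two percent of substrate gone to product
* how the opening rate goes with [substrate] round the charge of the spring run: the exponent of the rate at two percent of substrate gone to product (one fixed amount of product, the same in the runs compared)
* product in the winter run at 5.0 h, as a share of the substrate charged

- Overall: substrate -> product, with free catalyst as catalyst.
- Constant volume, constant temperature.
- The analysis sees a species whether free or bound.
- An order is taken over about fifteen percent of the charge, up and down.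

The dusk run was the winter flask already run once, so I committed to its last reading, 43.4% of the charge, with a scatter of 0.0833%. I still wanted to see whether that share made sense.

In fractions of the charge, the dusk run opened at 0.103 h⁻¹, read from its second point. Two extreme flasks can be solved in the head. If the rate ignored substrate and held that pace, the share at 5.0 h would be 51.7%. If the rate fell in step with substrate (pseudo-first-order), the share would be 40.4%.

From spring to dusk, the opening rates gave a substrate exponent of 0.590. That is a chord across the opening rates, not the local slope, and it lies between zero and one, so I held the extremes as an estimate, not a bound, on the later run. The dusk share stood above the lower extreme and below the upper one, nearer the lower. The same chord for catalyst, spring to noon, gave 0.909.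

The mean rate of the dusk run over its opening rate came to 0.839; I call this ratio the kept pace. Replacing the curve by its mean cost little, since the dusk slope around mid-run was 0.205 M h⁻¹ against a mean of 0.208 M h⁻¹.

The forecast gave 0.92 for the catalyst order, 0.72 for the substrate order, which stood above my chord, and 43.3% for the share, this last on the ground that “The winter charge and time are the same as dusk”.

The flask gave 0.97, 0.74 and 43.3%.

    free catalyst + substrate ⇌ catalyst-substrate complex (10.73 M⁻¹ h⁻¹, 1.040 h⁻¹)
    catalyst-substrate complex → product + free catalyst (22.28 h⁻¹)
    catalyst-substrate complex → spent catalyst + substrate (0.5832 h⁻¹)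
    substrate + product → 2 product (0.07848 M⁻¹ h⁻¹)

The winter run kept 0.838 of its opening pace, and it stayed between the extremes because the turning of catalyst-substrate complex into spent catalyst and substrate and the step in which product turns substrate into more product pull against each other. Without the turning of catalyst-substrate complex into spent catalyst and substrate, the winter run reaches 63.6%, above the upper extreme. Without substrate being turned into product by product, it reaches 28.5%, below the lower extreme. The spring run, by the same measure, kept 0.687.

(The runs were computed on assumed constants, noise included.)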